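**Plan**
- Retrosynthesis: the C11/C12 aldehydes come from a diester; ring B is cut at C9–C10 and C7–C8 (Diels–Alder of a ring-A vinylcyclohexene with an acetylenic diester) and at C5–C6 (vinyl coupling); the chain is cut at C3′=C4′ (Wittig) and at C4–C1′.
- Enabling feature: in ring A the C3 chlorine and the chain carbon C1′ on quaternary C4 are trans-vicinal, and C4 is flanked by C5, which can carry a carbinol oxygen. A chloronium ion on a C3=C4 alkene can therefore pull C1′ from C5 to C4, setting C3 and C4 together and leaving a C5 ketone for ring-B annulation.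
- Forward order: ring A from (R)-carvone → Grignard at C5 → chloronium 1,2-shift → enol triflate and vinyl → ring B (cycloaddition, isomerisation, hydrogenation) → C1 inversion through the Δ1 alkene and its α-epoxide → chain completion → diol → dialdehyde.
- Stereochemistry: the carvone stereocentre (as a 1β-oxygen) directs the Grignard addition; the shift relays that centre to C4 and C3; the 1β-benzyloxy and 4β-methyl groups direct the cycloaddition (C10); C9 and C5 are set by protonation and hydrogenation anti to the β-methyls; 1α-OH arises from α-epoxidation and trans-diaxial hydride opening.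

Key step: step 6

Remark: target numbering is used for all intermediates (decalin C1–C10, C11 on C9, C12 on C8, chain C1′–C4′ on C4; in the ring-A monocycles C5 is the carbonyl carbon, C4 its methyl-bearing α-carbon, C1 the oxygen-bearing carbon, C10 the α′-carbon); β is the face of the C10 methyl in the target.

Step 1
Reactants: 1 (R)-(−)-carvone
Product: 2 (5R,6S)-2,6-dimethyl-5-(prop-1-en-2-yl)cyclohex-2-en-1-one
Conditions: LDA, THF, −78 °C; MeI, −78 → 0 °C
Reagents that add atoms: iodomethane, CI
Why: Kinetic α′-deprotonation and enolate alkylation should place the C10 methyl trans to the C1 isopropenyl group; this centre only relays selectivity and is erased in step 7.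

Step 2
Reactants: 2 (5R,6S)-2,6-dimethyl-5-(prop-1-en-2-yl)cyclohex-2-en-1-one
Product: 4 (5R,6S)-5-acetyl-2,6-dimethylcyclohex-2-en-1-one, via ozonide 3 (not isolated)
Conditions: O3, CH2Cl2, −78 °C; then Me2S, −78 °C → rt
Reagents that add atoms: ozone, [O-][O+]=O
Why: Ozonolysis should cleave the electron-rich 1,1-disubstituted alkene and spare the electron-poor enone double bond, as known for carvone.

Step 3
Reactants: 4 (5R,6S)-5-acetyl-2,6-dimethylcyclohex-2-en-1-one
Product: 5 (5R,6S)-5-acetoxy-2,6-dimethylcyclohex-2-en-1-one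
Conditions: mCPBA, TFA (cat.), CH2Cl2, 0 °C → rt
Reagents that add atoms: 3-chloroperbenzoic acid, OOC(=O)c1cccc(Cl)c1
Why: Baeyer–Villiger oxidation of the saturated methyl ketone should proceed with migration of the secondary ring carbon and retention at C1; the conjugated ketone and its alkene react far more slowly.

Step 4
Reactants: 5 (5R,6S)-5-acetoxy-2,6-dimethylcyclohex-2-en-1-one; 6 [2-(1,3-dioxolan-2-yl)ethyl]magnesium bromide
Product: 8 (1R,5R,6S)-1-[2-(1,3-dioxolan-2-yl)ethyl]-2,6-dimethylcyclohex-2-ene-1,5-diol, via acetate 7 (not isolated)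
Conditions: 6, anhydrous CeCl3, THF, −78 °C; then K2CO3 (cat.), MeOH, rt
Reagents that add atoms: none
Why: 1,2-Addition of the non-basic organocerium reagent (Imamoto conditions) should occur by axial attack trans to the C1 oxygen substituent, as for carvone, giving the C5 carbinol with the chain α; methanolysis then frees the secondary alcohol.

Step 5
Reactants: 8 (1R,5R,6S)-1-[2-(1,3-dioxolan-2-yl)ethyl]-2,6-dimethylcyclohex-2-ene-1,5-diol
Product: 9 (1R,5R,6S)-5-(benzyloxy)-1-[2-(1,3-dioxolan-2-yl)ethyl]-2,6-dimethylcyclohex-2-en-1-ol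
Conditions: NaH (1.05 equiv), BnBr (1.05 equiv), Bu4NI (cat.), THF, 0 °C → rt
Reagents that add atoms: benzyl bromide, BrCc1ccccc1
Why: Williamson etherification should alkylate the secondary alkoxide in preference to the hindered tertiary allylic one.

Step 6
Reactants: 9 (1R,5R,6S)-5-(benzyloxy)-1-[2-(1,3-dioxolan-2-yl)ethyl]-2,6-dimethylcyclohex-2-en-1-ol
Product: 10 (2S,3S,5R,6S)-5-(benzyloxy)-3-chloro-2-[2-(1,3-dioxolan-2-yl)ethyl]-2,6-dimethylcyclohexan-1-one
Conditions: NCS (1.1 equiv), Ph3P=S (10 mol %), CH2Cl2, −40 → 0 °C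
Reagents that add atoms: N-chlorosuccinimide, O=C1CCC(=O)N1Cl
Why: Proposed new method: the Lewis-base-activated chlorenium ion should add to C3=C4 on the β face, anti to the pseudo-axial C5 chain, and as the chloronium ion opens at tertiary C4 the antiperiplanar chain CH2 shifts from C5 to C4 while the C5 hydroxyl collapses to the ketone, an argument that rests on the tertiary cation character at C4 and the push of the carbinol oxygen. The closest known reaction type is the halonium-induced semipinacol rearrangement of tertiary allylic alcohols (ring expansion of 1-alkenylcyclobutanols and 1,2-aryl or alkyl shifts of exocyclic carbinols to α-quaternary β-halo ketones), which has not been shown for an unstrained primary alkyl group migrating within a cyclohex-2-en-1-ol. No ring is closed. The C4 quaternary centre is set by the suprafacial shift, the chain arriving on the α face it occupied at C5 (set in step 4), and the C3 chlorine is set anti to it by backside opening of the chloronium ion. The step needs migration to win over epoxide closure by the hydroxyl, ene-type proton loss and ring contraction; this is secured because A(1,2) strain with the C4 methyl holds the chain pseudo-axial and the hydroxyl pseudo-equatorial, so only the chain is aligned with the breaking C–Cl bond, and because carbonyl formation drives the shift. The acetal-masked chain and the benzyl ether leave no second nucleophilic alkene for the chlorenium ion.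

Step 7
Reactants: 10 (2S,3S,5R,6S)-5-(benzyloxy)-3-chloro-2-[2-(1,3-dioxolan-2-yl)ethyl]-2,6-dimethylcyclohexan-1-one
Product: 11 (3R,5S,6S)-3-(benzyloxy)-5-chloro-6-[2-(1,3-dioxolan-2-yl)ethyl]-2,6-dimethylcyclohex-1-en-1-yl trifluoromethanesulfonate
Conditions: KHMDS, THF, −78 °C; then PhNTf2, −78 → −30 °C
Reagents that add atoms: N-phenylbis(trifluoromethanesulfonimide), O=S(=O)(N(c1ccccc1)S(=O)(=O)C(F)(F)F)C(F)(F)F
Why: Enolisation is possible only toward C10 (C4 is quaternary), and O-triflation of the potassium enolate at low temperature should outrun β-elimination of the benzyloxy group (enol triflate formation).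

Step 8
Reactants: 11 (3R,5S,6S)-3-(benzyloxy)-5-chloro-6-[2-(1,3-dioxolan-2-yl)ethyl]-2,6-dimethylcyclohex-1-en-1-yl trifluoromethanesulfonate
Product: 12 ring-A diene: the C5-vinyl analogue of 11 (CH=CH2 in place of OTf; configuration at C1, C3 and C4 unchanged)
Conditions: Bu3SnCH=CH2, Pd(PPh3)4 (10 mol %), LiCl, CuCl, DMSO, 60 °C
Reagents that add atoms: tributyl(vinyl)stannane, CCCC[Sn](CCCC)(CCCC)C=C
Why: Copper-accelerated Stille coupling of a hindered cyclohexenyl triflate should give the semicyclic diene, as for 2,6,6-trimethylcyclohexenyl triflates.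

Step 9
Reactants: 12 ring-A diene; 13 dimethyl but-2-ynedioate
Product: 14 Diels–Alder adduct: decalin-5,8-diene with CO2Me on C8 and C9; 10β-methyl; 1β-benzyloxy; 3β-chloro; 4β-methyl; 4α-[2-(1,3-dioxolan-2-yl)ethyl]
Conditions: 13 (3 equiv), BHT (cat.), toluene, 110 °C, sealed tube
Reagents that add atoms: none
Why: Thermal Diels–Alder reaction of a 1-vinylcyclohexene with the acetylenic diester is known in the drimane series; the dienophile should add to the α face, anti to the allylic 1β-benzyloxy group and the 4β-methyl, so the new C10–C9 bond is α and the C10 methyl β.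

Step 10
Reactants: 14 Diels–Alder adduct
Product: 15 conjugated 5,7-diene diester: C5=C6 and C7=C8; 9α-H and 9β-CO2Me; other centres as in 14
Conditions: DBU (0.5 equiv), THF, rt
Reagents that add atoms: none
Why: Base-mediated prototropic shift from the doubly allylic C7 to C9 (vinylogous to the C9 ester) should give the conjugated diene, with C9 protonated on the α face anti to the C10 methyl, as in the polygodial series.

Step 11
Reactants: 15 conjugated 5,7-diene diester
Product: 16 dimethyl 3β-chloro-4α-[2-(1,3-dioxolan-2-yl)ethyl]-1β-hydroxy-4β,10β-dimethyl-5α,9α-H-decal-7-ene-8,9-dicarboxylate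
Conditions: H2 (1 atm), Pd(OH)2/C, EtOAc, rt
Reagents that add atoms: none
Why: Heterogeneous hydrogenation should saturate only the Δ5 bond from the α face (opposite the C4 and C10 β-methyls), fixing the trans ring fusion, and cleave the benzyl ether in the same operation; the conjugated Δ7 ester alkene and the alkyl chloride should survive.

Step 12
Reactants: 16 1β-hydroxy diester
Product: 17 Δ1-alkene diester: C1=C2 in place of the 1β-hydroxyl; other centres as in 16
Conditions: Burgess reagent, benzene, 50 °C
Reagents that add atoms: none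
Why: Burgess dehydration (syn-elimination of the C1 sulfamate) can use only the cis C2–H because C10 is quaternary, so only the Δ1 alkene should form.

Step 13
Reactants: 17 Δ1-alkene diester
Product: 18 1α,2α-epoxide of 17
Conditions: mCPBA, CH2Cl2, 0 °C → rt
Reagents that add atoms: 3-chloroperbenzoic acid, OOC(=O)c1cccc(Cl)c1
Why: Prilezhaev epoxidation should occur on the only non-conjugated alkene and from the α face, opposite the axial C10 methyl and the 3β-chlorine, as for 5α-Δ1-steroids.

Step 14
Reactants: 18 1α,2α-epoxide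
Product: 19 epoxy diester aldehyde: chain CH2CH2CHO on C4
Conditions: PPTS (cat.), acetone/H2O 9:1, 50 °C
Reagents that add atoms: water, O
Why: Mild acid-catalysed acetal hydrolysis should free the aldehyde; the hindered epoxide, deactivated by the neighbouring C–Cl bond, and the esters should tolerate PPTS.

Step 15
Reactants: 19 epoxy diester aldehyde
Product: 20 epoxy diester with the complete 4-methylpent-3-enyl chain
Conditions: i-PrPPh3+ I−, n-BuLi, THF, 0 °C; then 19, −78 → 0 °C
Reagents that add atoms: isopropyltriphenylphosphonium iodide, CC(C)[P+](c1ccccc1)(c1ccccc1)c1ccccc1.[I-]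
Why: Wittig olefination of the aldehyde with the non-stabilised isopropylidene ylide should complete the chain; esters and epoxide do not react at low temperature.

Step 16
Reactants: 20 epoxy diester
Product: 21 triol: 3β-chloro-1α-hydroxy-11,12-diol with Δ7 and the complete chain
Conditions: LiAlH4, THF, 0 → 40 °C
Reagents that add atoms: none
Why: Hydride should reduce both esters and open the 1α,2α-epoxide by trans-diaxial attack at C2 (Fürst–Plattner rule), leaving the axial 1α-alcohol as in 1α-hydroxy steroid syntheses; the hindered secondary chloride should be inert.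

Step 17
Reactants: 21 triol
Product: 22 target CNP0155449.1
Conditions: (COCl)2 (2.2 equiv), DMSO (4.5 equiv), CH2Cl2, −78 °C; then Et3N, −78 → −30 °C
Reagents that add atoms: none
Why: Swern oxidation activates both primary alcohols before base is added and should give the ene-dialdehyde without lactol formation or C9 epimerisation, as in polygodial syntheses; the axial neopentyl 1α-hydroxyl should be activated much more slowly by the limited amount of reagent.

**Compound list**
1 | (R)-(−)-carvone | CC1=CC[C@@H](C(C)=C)CC1=O | starting material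
2 | (5R,6S)-2,6-dimethyl-5-(prop-1-en-2-yl)cyclohex-2-en-1-one | CC1=CC[C@@H](C(C)=C)[C@H](C)C1=O | intermediate
3 | ozonide of 2: (5R,6S)-2,6-dimethyl-5-(3-methyl-1,2,4-trioxolan-3-yl)cyclohex-2-en-1-one | CC1=CC[C@@H](C2(C)OOCO2)[C@H](C)C1=O | intermediate (not isolated)
4 | (5R,6S)-5-acetyl-2,6-dimethylcyclohex-2-en-1-one | CC1=CC[C@@H](C(C)=O)[C@H](C)C1=O | intermediate
5 | (5R,6S)-5-acetoxy-2,6-dimethylcyclohex-2-en-1-one | CC1=CC[C@@H](OC(C)=O)[C@H](C)C1=O | intermediate
6 | [2-(1,3-dioxolan-2-yl)ethyl]magnesium bromide | Br[Mg]CCC1OCCO1 | starting material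
7 | (1R,5R,6S)-5-acetoxy-1-[2-(1,3-dioxolan-2-yl)ethyl]-2,6-dimethylcyclohex-2-en-1-ol | CC1=CC[C@@H](OC(C)=O)[C@H](C)[C@]1(O)CCC2OCCO2 | intermediate (not isolated)
8 | (1R,5R,6S)-1-[2-(1,3-dioxolan-2-yl)ethyl]-2,6-dimethylcyclohex-2-ene-1,5-diol | CC1=CC[C@@H](O)[C@H](C)[C@]1(O)CCC2OCCO2 | intermediate
9 | (1R,5R,6S)-5-(benzyloxy)-1-[2-(1,3-dioxolan-2-yl)ethyl]-2,6-dimethylcyclohex-2-en-1-ol | CC1=CC[C@@H](OCc2ccccc2)[C@H](C)[C@]1(O)CCC3OCCO3 | intermediate
10 | (2S,3S,5R,6S)-5-(benzyloxy)-3-chloro-2-[2-(1,3-dioxolan-2-yl)ethyl]-2,6-dimethylcyclohexan-1-one | O=C1[C@](C)(CCC3OCCO3)[C@@H](Cl)C[C@@H](OCc2ccccc2)[C@@H]1C | intermediate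
11 | (3R,5S,6S)-3-(benzyloxy)-5-chloro-6-[2-(1,3-dioxolan-2-yl)ethyl]-2,6-dimethylcyclohex-1-en-1-yl trifluoromethanesulfonate | CC1=C(OS(=O)(=O)C(F)(F)F)[C@](C)(CCC3OCCO3)[C@@H](Cl)C[C@H]1OCc2ccccc2 | intermediate
12 | ring-A diene: 1-ethenyl analogue of 11 (vinyl on C5; 1β-OBn; 3β-Cl; 4β-Me; 4α-dioxolanylethyl) | CC1=C(C=C)[C@](C)(CCC3OCCO3)[C@@H](Cl)C[C@H]1OCc2ccccc2 | intermediate
13 | dimethyl but-2-ynedioate | COC(=O)C#CC(=O)OC | starting material
14 | Diels–Alder adduct: decalin-5,8-diene 8,9-dimethyl diester; 10β-Me; 1β-OBn; 3β-Cl; 4β-Me; 4α-dioxolanylethyl | COC(=O)C1=C(C(=O)OC)[C@@]2(C)[C@H](OCc3ccccc3)C[C@H](Cl)[C@@](C)(CCC4OCCO4)C2=CC1 | intermediate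
15 | conjugated 5,7-diene diester; 9β-CO2Me | COC(=O)C1=CC=C2[C@](C)(CCC4OCCO4)[C@@H](Cl)C[C@@H](OCc3ccccc3)[C@]2(C)[C@H]1C(=O)OC | intermediate
16 | 1β-hydroxy Δ7 diester; trans-decalin (5α-H) | COC(=O)C1=CC[C@H]2[C@](C)(CCC4OCCO4)[C@@H](Cl)C[C@@H](O)[C@]2(C)[C@H]1C(=O)OC | intermediate
17 | Δ1,Δ7-diene diester | COC(=O)C1=CC[C@H]2[C@](C)(CCC4OCCO4)[C@@H](Cl)C=C[C@]2(C)[C@H]1C(=O)OC | intermediate
18 | 1α,2α-epoxy Δ7 diester | COC(=O)C1=CC[C@H]2[C@](C)(CCC4OCCO4)[C@@H](Cl)[C@@H]3O[C@@H]3[C@]2(C)[C@H]1C(=O)OC | intermediate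
19 | 1α,2α-epoxy diester with CH2CH2CHO chain | COC(=O)C1=CC[C@H]2[C@](C)(CCC=O)[C@@H](Cl)[C@@H]3O[C@@H]3[C@]2(C)[C@H]1C(=O)OC | intermediate
20 | 1α,2α-epoxy diester with 4-methylpent-3-enyl chain | COC(=O)C1=CC[C@H]2[C@](C)(CCC=C(C)C)[C@@H](Cl)[C@@H]3O[C@@H]3[C@]2(C)[C@H]1C(=O)OC | intermediate
21 | 3β-chloro-1α,11,12-triol (Δ7) | OCC1=CC[C@H]2[C@](C)(CCC=C(C)C)[C@@H](Cl)C[C@H](O)[C@]2(C)[C@H]1CO | intermediate
22 | CNP0155449.1: 3β-chloro-1α-hydroxy-4α-(4-methylpent-3-enyl)-4β,10β-dimethyl-5α,9α-H-decal-7-ene-8,9β-dicarbaldehyde | CC(C)=CCC[C@]1(C)[C@@H](Cl)C[C@H](O)[C@]2(C)[C@@H](C=O)C(C=O)=CC[C@@H]12 | target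

**Count and risks**
Total steps: 17. Longest linear sequence: 17 (from 1).

Step 6 (Proposed new method). The chloronium ion may lose a proton (ene-type allylic chlorination) or be captured by the hydroxyl before the alkyl shift occurs. The fallback uses known chemistry, sets out from 9 and returns at 10. Hydroxyl-directed epoxidation of 9 (VO(acac)2, t-BuOOH) should give the syn epoxy alcohol, (1R,5R,6S)-5-(benzyloxy)-1-[2-(1,3-dioxolan-2-yl)ethyl]-2,6-dimethyl-2,3-epoxycyclohexan-1-ol with the epoxide cis to the hydroxyl F1. The Lewis-acid-induced 2,3-epoxy alcohol semipinacol rearrangement (BF3·OEt2, CH2Cl2, −78 °C; anti 1,2-alkyl shift) should then give the β-hydroxy ketone, (2R,3S,5R,6S)-5-(benzyloxy)-2-[2-(1,3-dioxolan-2-yl)ethyl]-3-hydroxy-2,6-dimethylcyclohexan-1-one F2. Chlorination with retention (SOCl2, dioxane, SNi) would return to 10; this last step is itself exposed to cationic rearrangement at the neopentyl carbinol.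

Step 12. The neopentyl sulfamate may ionise, with migration of the C10 methyl, instead of undergoing syn-elimination. The fallback sets out from 16 and returns at 17. Acylation of 16 with phenyl chlorothionoformate (pyridine, DMAP) should give the O-phenyl thionocarbonate of 16 F3, whose concerted thermal syn-elimination (Chugaev type, o-dichlorobenzene, 180 °C) avoids an ion pair.

Step 17. The oxidation may also attack the 1α-hydroxyl, or, if reagent is held back, stop at a hydroxy aldehyde that closes to a lactol. The fallback sets out from 21 and returns at 22. Persilylation (TESOTf, 2,6-lutidine) should give the 1,11,12-tris(triethylsilyl) ether of 21 F4. Swern conditions are known to oxidise primary triethylsilyl ethers directly to aldehydes while secondary ones survive, which should give the 1-O-triethylsilyl ether of 22 F5. HF·pyridine (THF, 0 °C) would then free the 1α-hydroxyl.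

Further compounds
F1 | step 6 | syn 2,3-epoxy alcohol from 9 (epoxide cis to the tertiary hydroxyl) | C[C@@]12O[C@H]2C[C@@H](OCc3ccccc3)[C@H](C)[C@]1(O)CCC4OCCO4
F2 | step 6 | (2R,3S,5R,6S)-5-(benzyloxy)-2-[2-(1,3-dioxolan-2-yl)ethyl]-3-hydroxy-2,6-dimethylcyclohexan-1-one | O=C1[C@](C)(CCC3OCCO3)[C@@H](O)C[C@@H](OCc2ccccc2)[C@@H]1C
F3 | step 12 | O-phenyl thionocarbonate of 16 at the 1β-oxygen | COC(=O)C1=CC[C@H]2[C@](C)(CCC4OCCO4)[C@@H](Cl)C[C@@H](OC(=S)Oc3ccccc3)[C@]2(C)[C@H]1C(=O)OC
F4 | step 17 | 1,11,12-tris(triethylsilyl) ether of 21 | CC[Si](CC)(CC)OCC1=CC[C@H]2[C@](C)(CCC=C(C)C)[C@@H](Cl)C[C@H](O[Si](CC)(CC)CC)[C@]2(C)[C@H]1CO[Si](CC)(CC)CC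
F5 | step 17 | 1-O-triethylsilyl ether of 22 | O=CC1=CC[C@H]2[C@](C)(CCC=C(C)C)[C@@H](Cl)C[C@H](O[Si](CC)(CC)CC)[C@]2(C)[C@H]1C=O
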